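The constants used here belong to no real substance; the result is computed.

the same everywhere: substrate 5.0 mM; coupling partner 5.50 mM; free catalyst 10 µM; time 50 s
- oak: temperature 25 °C
- ash: at −15 °C until 10 s, from then on at 25 °C
- maple: temperature −15 °C
- birch: temperature 5 °C

* the best flask by amount of target, in percent of the substrate charged; "all alike" if 1.5 percentage points covers them all (oak / ash / maple / birch / all alike)
* amount of target at the end, in percent of the substrate charged, oak
* amount of target at the end, in percent of the substrate charged, ash
* amount of target at the end, in percent of the substrate charged, maple
* amount of target at the end, in percent of the substrate charged, birch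

- the constants hold at 5 °C; other temperatures follow from the activation energies and enthalpies

    substrate + free catalyst → catalyst intermediate A (k1 = 2.1 × 10⁵ M⁻¹ s⁻¹, Ea1 = 18.0 kJ mol⁻¹)
    catalyst intermediate A → catalyst intermediate B (k2 = 4.0 s⁻¹, Ea2 = 58.0 kJ mol⁻¹)
    coupling partner + catalyst intermediate B → catalyst intermediate C (k3 = 49000 M⁻¹ s⁻¹, Ea3 = 19.0 kJ mol⁻¹)
    catalyst intermediate C ⇌ free catalyst + target (K4 = 0.0021 M, k4 = 27 s⁻¹, Ea4 = 55.0 kJ mol⁻¹, ΔH4 = −4.00 kJ mol⁻¹)
    target + free catalyst ⇌ isomer of the product + free catalyst, rate k5*[free catalyst]*[target] forward; the back reaction follows from the equilibrium constant (K5 = 1.3, k5 = 430 M⁻¹ s⁻¹, Ea5 = 43.0 kJ mol⁻¹, ΔH5 = −29.0 kJ mol⁻¹)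
    (constants at 5 °C)

- The ratio of substrate to free catalyst is 500 in each flask, so a catalyst molecule must go round the cycle that many times to convert the charge, and each round adds 0.200% of the charge as target.
- A first way to the fraction converted in birch counts one wait per round, the rate-limiting step catalyst intermediate A → catalyst intermediate B (k2 = 4.0 s⁻¹, Ea2 = 58.0 kJ mol⁻¹), which lasts 0.250 s at 5 °C, longer than the other waits together; over 50 s this gives 40.0% of the charge.
- A second way adds up the waits of a full round at the starting fractions, 9.52 × 10⁻⁴ s for capture of substrate, 0.250 s for the rearrangement, 0.00371 s for capture of coupling partner and 0.0370 s for release of target, so a round in birch takes 0.292 s and the flask reaches 34.3%.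
- The two ways part, the first standing higher, and the first one cheats, because it keeps every catalyst molecule in catalyst intermediate A, whereas the sum places 85.6% of the catalyst there, the resting state, and 12.7% in catalyst intermediate C.
- The fractions fall during the run, so the curve can be replaced by its mean: with the mean fraction 0.829 in both capture waits, birch moves down by 0.11 percentage points, and the straight line is good enough there.
- At 25 °C the same sum, with each constant moved by its activation energy, gives 0.0567 s, and this hot round time, the summed waits of one catalyst molecule at the starting fractions, is the quantity carried forward.
- At −15 °C a round takes 1.99 s, so maple reaches 5.03% of the charge.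
- By this reckoning oak needs 28.4 s for its charge and so keeps 21.6 s of spare time, while ash makes 1.01% of the charge in its cold stretch, is reckoned through at 38.1 s and keeps 11.9 s; the spare time, in which target stands beside free catalyst with the reckoned conversion over, is longer in oak than in ash, so this reckoning puts ash first.
- The forecast also names ash, with 93.2% for oak, 96% for ash, 5% for maple and 34.1% for birch, on the ground that “oak loses more than ash, whose cold start leaves less time for that loss”.
- The simulation gives ash as the best flask, with target at 92.4% in oak, 95.9% in ash, 5.01% in maple and 34.1% in birch, and with isomer of the product at 7.44% in oak against 3.97% in ash, in the same order as the spare times.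
- The neighbouring flask is ash with 20 mM of substrate, where the hot round time allows 705 rounds in the hot stretch, but coupling partner, now the limiting reagent at 0.275 equiv, pays for 550 rounds, which is 27.5% of this charge; the simulated neighbour stands at 27.5% target with 0.0156% of its coupling partner left and 99.6% of its catalyst held as catalyst intermediate B.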